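**Retrosynthetic overview**
1. Target ⇐ Vilsmeier diformylation and hydrogenation (C8=C10, 2-methylallyl) ⇐ enol acetate 20 ⇐ propargylic acetate 19. A platinum-catalysed acyloxy shift/intramolecular cyclopropanation closes the cyclohexane ring and the cyclopropane together (bonds C7–C6 and C7–C11).
2. Enabling feature: the gem-dimethylcyclopropane (C6, C7, C11) shares its C6–C7 edge with the six-membered ring, and C7 is followed by C8H2–C10H(CH3). C7–C8–C10(CH3) is therefore a masked ethynyl methyl carbinol ester on C1, and C6/C11 an isobutenyl group on C5: a 1,6-enyne.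
3. 19 ⇐ bridged aryl ketone 16. C7' is set by allylsilane attack on the benzylic cation from the convex face; the oxepane ring comes from SNAr of the C1 alkoxide on a 2,4,6-trifluorophenyl ketone, whose other two fluorines become the phenol oxygens.
4. Cyclopentane triad (C4, C5, C1) ⇐ 1-acetylcyclopentene 11: cuprate addition at C5, then enolate hydroxylation at C1 (trans,trans); C4 from catalytic asymmetric conjugate addition to 3-methylcyclopent-2-enone (1).
5. Ring order: cyclopentane (from 1) → arene appended (step 4) → oxepane (step 9) → cyclohexane + cyclopropane (step 13); formyl groups last.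

Key step: step 13

Locants used for the terpenoid carbons: C1 = ring-fusion carbon bearing the ether oxygen; C2/C3 = cyclopentane CH2 groups; C4 = quaternary C–CH3; C5 = ring-fusion CH; C6/C7 = cyclopropane CH (C6 bonded to C5); C8 = CH2 next to C7; C10 = CH–CH3 bonded to C1; C11 = C(CH3)2; C7' = benzylic CH. Bridged intermediates are named as 2,5-methano-1-benzoxocines (= ethano-bridged 1-benzoxepines; ring positions 2, 5, 6 and 11 are C1, C4, C7' and C5).

Remark on the chemistry (assumption): the carbinol centres formed in steps 4, 8 and 10 (C7' in 8, 17 and 18; C10 in 14–19) arise as epimer mixtures and are left undefined in the SMILES, because each is erased later (oxidation, ionisation, acyloxy shift).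

**Step 1**
Reactants: 1 3-methylcyclopent-2-en-1-one
Product: 3 (R)-3-[(E)-hex-1-en-1-yl]-3-methylcyclopent-1-en-1-yl acetate, via diisobutylaluminium enolate 2 (not isolated)
Conditions: (E)-hex-1-enyl(diisobutyl)aluminium [from hex-1-yne, (i-Bu)2AlH, hexane, 55 °C], copper thiophene-2-carboxylate (CuTC, 5 mol%), chiral phosphinamine ligand (SimplePhos type), Et2O, −30 °C; then Ac2O, 0 °C to rt
Reagents that add atoms: (E)-hex-1-enyl(diisobutyl)aluminium CCCC/C=C/[Al](CC(C)C)CC(C)C; acetic anhydride CC(=O)OC(C)=O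
Why: Copper-catalysed asymmetric conjugate addition of an alkenylalane to a β-methyl cyclic enone (a known route to quaternary centres) should set C4 as R with the appropriate ligand enantiomer, and O-acetylation of the aluminium enolate preserves the C1=C5 enolate regiochemistry.

**Step 2**
Reactants: 3 (R)-3-[(E)-hex-1-en-1-yl]-3-methylcyclopent-1-en-1-yl acetate
Product: 5 (R)-3-[(E)-hex-1-en-1-yl]-3-methylcyclopent-1-en-1-yl trifluoromethanesulfonate, via lithium enolate 4 (not isolated)
Conditions: MeLi (2.1 equiv), THF, 0 °C; then PhNTf2, −78 °C to rt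
Reagents that add atoms: N-phenylbis(trifluoromethanesulfonimide) O=S(=O)(N(c1ccccc1)S(=O)(=O)C(F)(F)F)C(F)(F)F
Why: Methyllithium cleavage of the enol acetate regenerates the regiodefined lithium enolate, which is O-sulfonylated by PhNTf2 to the enol triflate (enolate trapping), C4 being untouched.

**Step 3**
Reactants: 5 (R)-3-[(E)-hex-1-en-1-yl]-3-methylcyclopent-1-en-1-yl trifluoromethanesulfonate
Product: 6 (S)-3-formyl-3-methylcyclopent-1-en-1-yl trifluoromethanesulfonate
Conditions: OsO4 (2 mol%), NaIO4, 2,6-lutidine, 1,4-dioxane–H2O, rt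
Reagents that add atoms: sodium periodate [Na+].[O-]I(=O)(=O)=O
Why: Lemieux–Johnson oxidative cleavage should take the electron-rich disubstituted alkene in preference to the electron-poor enol triflate and so cuts the hexenyl group down to the C7' aldehyde.

**Step 4**
Reactants: 6 (S)-3-formyl-3-methylcyclopent-1-en-1-yl trifluoromethanesulfonate; 7 1,3,5-trifluorobenzene
Product: 8 (3S)-3-[hydroxy(2,4,6-trifluorophenyl)methyl]-3-methylcyclopent-1-en-1-yl trifluoromethanesulfonate (both carbinol epimers)
Conditions: 7, n-BuLi, THF, −78 °C; then 6, −78 °C; aq NH4Cl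
Reagents that add atoms: none
Why: Directed lithiation of 7 between two fluorine atoms and 1,2-addition of the aryllithium to the aldehyde at −78 °C (below the onset of benzyne formation) appends the future phloroglucinol ring; the new carbinol centre is erased in step 5.

**Step 5**
Reactants: 8 (3S)-3-[hydroxy(2,4,6-trifluorophenyl)methyl]-3-methylcyclopent-1-en-1-yl trifluoromethanesulfonate
Product: 9 (S)-3-methyl-3-(2,4,6-trifluorobenzoyl)cyclopent-1-en-1-yl trifluoromethanesulfonate
Conditions: Dess–Martin periodinane, NaHCO3, CH2Cl2, rt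
Reagents that add atoms: none
Why: Dess–Martin oxidation gives the aryl ketone whose carbonyl group activates the ortho and para fluorines for the nucleophilic aromatic substitutions of step 9.

**Step 6**
Reactants: 9 (S)-3-methyl-3-(2,4,6-trifluorobenzoyl)cyclopent-1-en-1-yl trifluoromethanesulfonate
Product: 11 (S)-1-[3-methyl-3-(2,4,6-trifluorobenzoyl)cyclopent-1-en-1-yl]ethan-1-one, via 1-ethoxyvinyl diene 10 (not isolated)
Conditions: tributyl(1-ethoxyvinyl)stannane, Pd(PPh3)4 (5 mol%), LiCl, 1,4-dioxane, 90 °C; then 1 M HCl, THF, rt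
Reagents that add atoms: tributyl(1-ethoxyvinyl)stannane CCCC[Sn](CCCC)(CCCC)C(=C)OCC; water O
Why: Stille coupling of the enol triflate with an acetyl anion equivalent followed by enol ether hydrolysis gives the 1-acetylcyclopentene in which C5 is the β-carbon and the acetyl carbon is C10 with its methyl group.

**Step 7**
Reactants: 11 (S)-1-[3-methyl-3-(2,4,6-trifluorobenzoyl)cyclopent-1-en-1-yl]ethan-1-one
Product: 13 1-[(1R,2R,3S)-1-hydroxy-3-methyl-2-(2-methylprop-1-en-1-yl)-3-(2,4,6-trifluorobenzoyl)cyclopentyl]ethan-1-one, via bromomagnesium enolate 12 (not isolated)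
Conditions: (2-methylprop-1-enyl)magnesium bromide (2.2 equiv), CuBr·SMe2 (1.1 equiv), THF, −78 to −40 °C; then 2-(phenylsulfonyl)-3-phenyloxaziridine, −78 to −20 °C; aq NH4Cl
Reagents that add atoms: (2-methylprop-1-enyl)magnesium bromide CC(C)=C[Mg]Br; 2-(phenylsulfonyl)-3-phenyloxaziridine O=S(=O)(N1OC1c1ccccc1)c1ccccc1
Why: Cuprate conjugate addition should deliver the isobutenyl group to C5 anti to the bulky twisted aroyl group on the adjacent quaternary C4, and electrophilic hydroxylation of the enolate by the N-sulfonyloxaziridine should then occur at C1 anti to the new C5 substituent, which gives the trans,trans triad with the C1 hydroxyl cis to the aroyl group as step 9 requires.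

**Step 8**
Reactants: 13 1-[(1R,2R,3S)-1-hydroxy-3-methyl-2-(2-methylprop-1-en-1-yl)-3-(2,4,6-trifluorobenzoyl)cyclopentyl]ethan-1-one
Product: 14 2-[(1R,2R,3S)-1-hydroxy-3-methyl-2-(2-methylprop-1-en-1-yl)-3-(2,4,6-trifluorobenzoyl)cyclopentyl]but-3-yn-2-ol (C10 epimers)
Conditions: ethynylmagnesium bromide (3.5 equiv), THF, −40 to 0 °C
Reagents that add atoms: ethynylmagnesium bromide C#C[Mg]Br
Why: Chelation-assisted Grignard addition to the α-alkoxy methyl ketone should outpace attack on the neopentyl aryl ketone (which the cis C1 alkoxide can mask as a hemiketal), and the configuration of the new carbinol C10 does not matter because C10 becomes trigonal in step 13.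

**Step 9**
Reactants: 14 2-[(1R,2R,3S)-1-hydroxy-3-methyl-2-(2-methylprop-1-en-1-yl)-3-(2,4,6-trifluorobenzoyl)cyclopentyl]but-3-yn-2-ol
Product: 16 2-(2-hydroxybut-3-yn-2-yl)-5-methyl-11-(2-methylprop-1-en-1-yl)-7,9-bis(prop-2-en-1-yloxy)-3,4-dihydro-2H-2,5-methano-1-benzoxocin-6(5H)-one, via 7,9-difluoro benzoxocinone 15 (not isolated)
Conditions: NaH, DMF, 0 °C to rt; then prop-2-en-1-ol, NaH, 60 °C
Reagents that add atoms: prop-2-en-1-ol C=CCO
Why: Intramolecular SNAr of the tertiary C1 alkoxide at the ketone-activated ortho fluorine closes the oxepane (seven-membered closure is preferred to the eight-membered one open to the C10 alkoxide, and only the cis arrangement from step 7 can bridge), and the remaining ortho and para fluorines are then displaced by allyl alkoxide to install the two protected phenol oxygens.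

**Step 10**
Reactants: 16 bridged bis(allyloxy) aryl ketone (name as in step 9)
Product: 17 2-(2-hydroxybut-3-yn-2-yl)-5-methyl-11-(2-methylprop-1-en-1-yl)-7,9-bis(prop-2-en-1-yloxy)-3,4,5,6-tetrahydro-2H-2,5-methano-1-benzoxocin-6-ol (C6 epimers)
Conditions: (i-Bu)2AlH, CH2Cl2, −78 to 0 °C; Rochelle salt work-up
Reagents that add atoms: none
Why: Hydride reduction of the hindered aryl ketone with (i-Bu)2AlH at or below 0 °C leaves the alkyne and the allyl ethers alone and gives the C7' carbinol, whose configuration is irrelevant because C7' is ionised in step 12.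

**Step 11**
Reactants: 17 bridged benzylic alcohol (name as in step 10)
Product: 18 2-[6-(acetyloxy)-5-methyl-11-(2-methylprop-1-en-1-yl)-7,9-bis(prop-2-en-1-yloxy)-3,4,5,6-tetrahydro-2H-2,5-methano-1-benzoxocin-2-yl]but-3-yn-2-yl acetate
Conditions: Ac2O, DMAP, Et3N, CH2Cl2, rt to 40 °C
Reagents that add atoms: acetic anhydride CC(=O)OC(C)=O
Why: DMAP-catalysed acetylation esterifies the benzylic carbinol (leaving group for step 12) and the tertiary propargylic carbinol (migrating group for step 13), and removes the free hydroxyl that could otherwise capture the benzylic cation.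

**Step 12**
Reactants: 18 diacetate (name as in step 11)
Product: 19 2-[5-methyl-6-(2-methylprop-2-en-1-yl)-11-(2-methylprop-1-en-1-yl)-7,9-bis(prop-2-en-1-yloxy)-3,4,5,6-tetrahydro-2H-2,5-methano-1-benzoxocin-2-yl]but-3-yn-2-yl acetate (C6 substituent anti to the C3–C4 bridge)
Conditions: trimethyl(2-methylallyl)silane, TMSOTf (5 mol%), CH2Cl2, −78 °C
Reagents that add atoms: trimethyl(2-methylprop-2-en-1-yl)silane C=C(C)C[Si](C)(C)C
Why: Hosomi–Sakurai allylation: the 2,4,6-trialkoxybenzylic acetate ionises far more readily than the tertiary propargylic acetate, and the planar C7' cation held in the bicyclo[4.2.1] frame should be attacked by the allylsilane from the convex face (syn to the one-carbon bridge C5 and anti to the C2–C3 bridge), which sets C7' as in the target.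

**Step 13**
Reactants: 19 propargylic acetate (name as in step 12)
Product: 20 pentacyclic enol acetate: cyclohexene ring C1–C5–C6–C7–C8(OAc)=C10(CH3) cis-fused to the 11,11-dimethylcyclopropane C6–C7–C11 (C11 syn to H5); aryl ring 7,9-bis(allyloxy); C7' carries 2-methylallyl
Conditions: PtCl2 (5 mol%), toluene, 80 °C
Reagents that add atoms: none
Why: Ohloff–Rautenstrauch cycloisomerisation: PtCl2 activates the terminal alkyne C7≡C8, the acetate shifts from C10 to C8 through a 1,3-dioxolenium ion (1,2-acyloxy migration), and the resulting platinum vinylcarbenoid at C7 adds to the isobutenyl alkene C6=C11 (the order of acyl shift and alkene attack may be reversed without changing the outcome). The closest known reaction is the metal-catalysed (ZnCl2, PtCl2, AuCl3) conversion of tertiary 1,6-enyne propargylic acetates of the dehydrolinalyl acetate type into bicyclo[4.1.0]hept-2-en-2-yl acetates (carane skeleton). The six-membered ring closes by the C7–C6 bond (carbenoid carbon to the proximal alkene carbon, tether C7–C8–C10–C1–C5–C6) and the cyclopropane by the C7–C11 bond in the same stereospecific [2+1] addition, so C6/C7 are necessarily cis-fused. Facial control comes from C5: allylic 1,3-strain keeps H5 eclipsed with the alkene and its Z-methyl group, and the tether through C1 then brings C7 to the face that leaves C11 syn to H5 and anti to the quaternary C4, which is the target configuration at C6 and C7. The step needs 1,2- rather than 1,3-acyloxy migration and reaction at C6=C11 rather than at the three terminal alkenes; the terminal alkyne favours the 1,2-shift and only C6=C11 is within reach of a six-membered transition state. The enol acetate left at C8=C10 is the handle for removing the C8 oxygen and setting C10.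

**Step 14**
Reactants: 20 pentacyclic enol acetate
Product: 22 pentacyclic C8 enol triflate (C8(OTf)=C10(CH3); otherwise as 20), via lithium enolate 21 (not isolated)
Conditions: MeLi (2.2 equiv), THF, −78 °C; then PhNTf2, −78 to 0 °C
Reagents that add atoms: N-phenylbis(trifluoromethanesulfonimide) O=S(=O)(N(c1ccccc1)S(=O)(=O)C(F)(F)F)C(F)(F)F
Why: Methyllithium cleavage of the enol acetate at −78 °C gives the regiodefined lithium enolate, which is trapped as the enol triflate before β-elimination of the C1 aryloxide can intervene.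

**Step 15**
Reactants: 22 pentacyclic C8 enol triflate
Product: 23 pentacyclic C8=C10 alkene with free 7,9-phenols and a C7' 2-methylallyl group
Conditions: Pd(OAc)2 (5 mol%), PPh3, HCO2H, Et3N, DMF, 60 °C
Reagents that add atoms: none
Why: Palladium-catalysed formate reduction of the enol triflate gives the C8=C10 alkene, and the same zerovalent palladium/formate system cleaves both allyl aryl ethers (Tsuji–Trost deallylation) to free the phenols.

**Step 16**
Reactants: 23 pentacyclic alkene diphenol
Product: 24 bis-deformyl target (the target lacking its two formyl groups)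
Conditions: H2 (3 atm), Raney nickel, EtOH, rt
Reagents that add atoms: none
Why: Heterogeneous hydrogenation reduces the 2-methylallyl group to isobutyl and should add hydrogen to C8=C10 from the face opposite the gem-dimethylcyclopropane (as in the hydrogenation of car-2-ene and car-3-ene to cis-carane), which sets C10 with its methyl group cis to the cyclopropane.

**Step 17**
Reactants: 24 bis-deformyl target
Product: 26 target CNP0202714.1, via bis(iminium) salt 25 (not isolated)
Conditions: POCl3, DMF, EtOAc, 0 °C to rt; then H2O, 50 °C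
Reagents that add atoms: N,N-dimethylformamide CN(C)C=O; water O
Why: Vilsmeier–Haack formylation of the phloroglucinol-type ring can only occur at the two free positions (each ortho or para to three oxygen substituents), and hydrolysis of the bis(iminium) salt should give the dialdehyde 26.

**Compound list**
1 | 3-methylcyclopent-2-en-1-one | CC1=CC(=O)CC1 | starting material
2 | diisobutylaluminium (R)-3-[(E)-hex-1-en-1-yl]-3-methylcyclopent-1-en-1-olate | CC(C)C[Al](CC(C)C)OC1=C[C@@](C)(/C=C/CCCC)CC1 | intermediate (not isolated)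
3 | (R)-3-[(E)-hex-1-en-1-yl]-3-methylcyclopent-1-en-1-yl acetate | CC(=O)OC1=C[C@@](C)(/C=C/CCCC)CC1 | intermediate
4 | lithium (R)-3-[(E)-hex-1-en-1-yl]-3-methylcyclopent-1-en-1-olate | [Li]OC1=C[C@@](C)(/C=C/CCCC)CC1 | intermediate (not isolated)
5 | (R)-3-[(E)-hex-1-en-1-yl]-3-methylcyclopent-1-en-1-yl trifluoromethanesulfonate | O=S(=O)(OC1=C[C@@](C)(/C=C/CCCC)CC1)C(F)(F)F | intermediate
6 | (S)-3-formyl-3-methylcyclopent-1-en-1-yl trifluoromethanesulfonate | O=S(=O)(OC1=C[C@@](C)(C=O)CC1)C(F)(F)F | intermediate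
7 | 1,3,5-trifluorobenzene | Fc1cc(F)cc(F)c1 | starting material
8 | (3S)-3-[hydroxy(2,4,6-trifluorophenyl)methyl]-3-methylcyclopent-1-en-1-yl trifluoromethanesulfonate (carbinol epimers) | O=S(=O)(OC1=C[C@@](C)(C(O)c2c(F)cc(F)cc2F)CC1)C(F)(F)F | intermediate
9 | (S)-3-methyl-3-(2,4,6-trifluorobenzoyl)cyclopent-1-en-1-yl trifluoromethanesulfonate | O=S(=O)(OC1=C[C@@](C)(C(=O)c2c(F)cc(F)cc2F)CC1)C(F)(F)F | intermediate
10 | (S)-[3-(1-ethoxyethenyl)-1-methylcyclopent-2-en-1-yl](2,4,6-trifluorophenyl)methanone | CCOC(=C)C1=C[C@@](C)(C(=O)c2c(F)cc(F)cc2F)CC1 | intermediate (not isolated)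
11 | (S)-1-[3-methyl-3-(2,4,6-trifluorobenzoyl)cyclopent-1-en-1-yl]ethan-1-one | CC(=O)C1=C[C@@](C)(C(=O)c2c(F)cc(F)cc2F)CC1 | intermediate
12 | bromomagnesium enolate of 13 lacking the C1 hydroxyl (exocyclic C1=C10 enolate; isobutenyl at C5 trans to the aroyl group) | CC(O[Mg]Br)=C1CC[C@](C)(C(=O)c2c(F)cc(F)cc2F)[C@H]1C=C(C)C | intermediate (not isolated)
13 | 1-[(1R,2R,3S)-1-hydroxy-3-methyl-2-(2-methylprop-1-en-1-yl)-3-(2,4,6-trifluorobenzoyl)cyclopentyl]ethan-1-one | CC(=O)[C@@]1(O)CC[C@](C)(C(=O)c2c(F)cc(F)cc2F)[C@H]1C=C(C)C | intermediate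
14 | 2-[(1R,2R,3S)-1-hydroxy-3-methyl-2-(2-methylprop-1-en-1-yl)-3-(2,4,6-trifluorobenzoyl)cyclopentyl]but-3-yn-2-ol (C10 epimers) | C#CC(C)(O)[C@@]1(O)CC[C@](C)(C(=O)c2c(F)cc(F)cc2F)[C@H]1C=C(C)C | intermediate
15 | 7,9-difluoro-2-(2-hydroxybut-3-yn-2-yl)-5-methyl-11-(2-methylprop-1-en-1-yl)-3,4-dihydro-2H-2,5-methano-1-benzoxocin-6(5H)-one (C11 substituent syn to the C3–C4 bridge) | O=C1c2c(F)cc(F)cc2O[C@]2(C(C)(O)C#C)CC[C@@]1(C)[C@H]2C=C(C)C | intermediate (not isolated)
16 | 2-(2-hydroxybut-3-yn-2-yl)-5-methyl-11-(2-methylprop-1-en-1-yl)-7,9-bis(prop-2-en-1-yloxy)-3,4-dihydro-2H-2,5-methano-1-benzoxocin-6(5H)-one | O=C1c2c(OCC=C)cc(OCC=C)cc2O[C@]2(C(C)(O)C#C)CC[C@@]1(C)[C@H]2C=C(C)C | intermediate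
17 | 2-(2-hydroxybut-3-yn-2-yl)-5-methyl-11-(2-methylprop-1-en-1-yl)-7,9-bis(prop-2-en-1-yloxy)-3,4,5,6-tetrahydro-2H-2,5-methano-1-benzoxocin-6-ol (C6 epimers) | OC1c2c(OCC=C)cc(OCC=C)cc2O[C@]2(C(C)(O)C#C)CC[C@@]1(C)[C@H]2C=C(C)C | intermediate
18 | 2-[6-(acetyloxy)-5-methyl-11-(2-methylprop-1-en-1-yl)-7,9-bis(prop-2-en-1-yloxy)-3,4,5,6-tetrahydro-2H-2,5-methano-1-benzoxocin-2-yl]but-3-yn-2-yl acetate | CC(=O)OC1c2c(OCC=C)cc(OCC=C)cc2O[C@]2(C(C)(OC(C)=O)C#C)CC[C@@]1(C)[C@H]2C=C(C)C | intermediate
19 | 2-[5-methyl-6-(2-methylprop-2-en-1-yl)-11-(2-methylprop-1-en-1-yl)-7,9-bis(prop-2-en-1-yloxy)-3,4,5,6-tetrahydro-2H-2,5-methano-1-benzoxocin-2-yl]but-3-yn-2-yl acetate (C6 substituent anti to the C3–C4 bridge) | C=C(C)C[C@H]1c2c(OCC=C)cc(OCC=C)cc2O[C@]2(C(C)(OC(C)=O)C#C)CC[C@@]1(C)[C@H]2C=C(C)C | intermediate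
20 | pentacyclic enol acetate: cyclohexene C1–C5–C6–C7–C8(OAc)=C10(CH3) cis-fused to the 11,11-dimethylcyclopropane (C11 syn to H5); 7,9-bis(allyloxy); C7' 2-methylallyl | C=C(C)C[C@H]1c2c(OCC=C)cc(OCC=C)cc2O[C@]23CC[C@@]1(C)[C@H]2[C@H]1[C@@H](C(OC(C)=O)=C3C)C1(C)C | intermediate
21 | lithium C8 enolate corresponding to 20 | C=C(C)C[C@H]1c2c(OCC=C)cc(OCC=C)cc2O[C@]23CC[C@@]1(C)[C@H]2[C@H]1[C@@H](C(O[Li])=C3C)C1(C)C | intermediate (not isolated)
22 | C8 enol triflate corresponding to 20 | C=C(C)C[C@H]1c2c(OCC=C)cc(OCC=C)cc2O[C@]23CC[C@@]1(C)[C@H]2[C@H]1[C@@H](C(OS(=O)(=O)C(F)(F)F)=C3C)C1(C)C | intermediate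
23 | pentacyclic C8=C10 alkene with free 7,9-phenols and C7' 2-methylallyl group | C=C(C)C[C@H]1c2c(O)cc(O)cc2O[C@]23CC[C@@]1(C)[C@H]2[C@H]1[C@@H](C=C3C)C1(C)C | intermediate
24 | bis-deformyl target (target lacking both formyl groups) | CC(C)C[C@H]1c2c(O)cc(O)cc2O[C@]23CC[C@@]1(C)[C@H]2[C@H]1[C@@H](C[C@@H]3C)C1(C)C | intermediate
25 | bis(N,N-dimethyliminium) salt of the target (written as the dichloride) | CC(C)C[C@H]1c2c(O)c(C=[N+](C)C)c(O)c(C=[N+](C)C)c2O[C@]23CC[C@@]1(C)[C@H]2[C@H]1[C@@H](C[C@@H]3C)C1(C)C.[Cl-].[Cl-] | intermediate (not isolated)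
26 | target CNP0202714.1 | CC(C)C[C@H]1c2c(O)c(C=O)c(O)c(C=O)c2O[C@]23CC[C@@]1(C)[C@H]2[C@H]1[C@@H](C[C@@H]3C)C1(C)C | target

Total step count: 17. Longest linear sequence: 17 steps (1 → 26).

**Steps most likely to fail**

Step 13 (key step). The acetate may migrate 1,3 to an allenyl acetate instead of 1,2; the platinum carbenoid may be diverted by the other alkenes; or it may add to the wrong alkene face.

Step 7. Facial discrimination between methyl and aroyl at C4 may be poor, or addition next to the quaternary centre sluggish, which would erode the C5/C1 configuration. Fallback (conjugate addition at the carbinol oxidation level), setting out from 8: TBSOTf/2,6-lutidine would give the silyl ether F1. Stille coupling as in step 6 would give the enol ether F2, and mild hydrolysis (PPTS, acetone–H2O) the enone F3. Cuprate addition, now anti to the much larger α-silyloxybenzyl group, would give the bromomagnesium enolate F4, and oxaziridine hydroxylation the ketol F5. Bu4NF would give the diol F6, and Dess–Martin oxidation of its secondary benzylic alcohol returns to 13.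

Step 16. Hydrogen may be delivered to the wrong face of C8=C10 (anchoring by the C1 ether oxygen or shielding by the cyclopentane), or the vinylcyclopropane may be hydrogenolysed on the metal surface.

**Further compounds**
F1 | step 7 | (3S)-3-[(tert-butyldimethylsilyloxy)(2,4,6-trifluorophenyl)methyl]-3-methylcyclopent-1-en-1-yl trifluoromethanesulfonate | O=S(=O)(OC1=C[C@@](C)(C(O[Si](C)(C)C(C)(C)C)c2c(F)cc(F)cc2F)CC1)C(F)(F)F
F2 | step 7 | 1-ethoxyvinyl diene corresponding to F1 | CCOC(=C)C1=C[C@@](C)(C(O[Si](C)(C)C(C)(C)C)c2c(F)cc(F)cc2F)CC1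
F3 | step 7 | 1-[(3S)-3-[(tert-butyldimethylsilyloxy)(2,4,6-trifluorophenyl)methyl]-3-methylcyclopent-1-en-1-yl]ethan-1-one | CC(=O)C1=C[C@@](C)(C(O[Si](C)(C)C(C)(C)C)c2c(F)cc(F)cc2F)CC1
F4 | step 7 | bromomagnesium enolate from conjugate addition to F3 | CC(O[Mg]Br)=C1CC[C@](C)(C(O[Si](C)(C)C(C)(C)C)c2c(F)cc(F)cc2F)[C@H]1C=C(C)C
F5 | step 7 | silyl ether ketol (13 with C7' as CH(OTBS)) | CC(=O)[C@@]1(O)CC[C@](C)(C(O[Si](C)(C)C(C)(C)C)c2c(F)cc(F)cc2F)[C@H]1C=C(C)C
F6 | step 7 | diol ketone (13 with C7' as CH(OH)) | CC(=O)[C@@]1(O)CC[C@](C)(C(O)c2c(F)cc(F)cc2F)[C@H]1C=C(C)C
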